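**Retrosynthetic overview**
1. Target 13 ⇐ C-18 alcohol 11 (CH2OH → CO2H) ⇐ 3,18-diol 8 (radical removal of the 3-OH through the cyclic thionocarbonate 9).
2. 8 ⇐ acyclic epoxy alcohol 4 in one cationic cascade that copies the class II diterpene cyclase path: ring A (C4–C5), then ring B (C9–C10) to the ent-labdan-8-yl cation, then H-9→C-8 and Me-10→C-9 shifts, then loss of H-1.
3. 4 ⇐ Sharpless epoxidation of (14E)-16-hydroxygeranylgeranyl acetate 3 ⇐ SeO2 ω-oxidation of geranylgeranyl acetate 2 ⇐ geranylgeraniol 1.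
4. Ring order: A, then B, in the same flask. The epoxide (absolute sense) and the E-alkene geometry (C-18 equatorial) together set C4, C5, C8 and C9.

Assumption: the target is 15-acetoxy-ent-halima-1(10),13E-dien-18-oic acid, (4S,5S,8R,9S); ring positions use labdane/halimane numbering, acyclic compounds use geranylgeraniol numbering, α/β mean the faces as drawn with H-5 β, and (2E,6E,10E)-geranylgeraniol is taken as the commercial starting material.

**Step 1**
Reactants: 1 (2E,6E,10E)-geranylgeraniol
Product: 2 (2E,6E,10E)-geranylgeranyl acetate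
Conditions: Ac2O, pyridine, DMAP (cat.), CH2Cl2, 0 °C → rt
Reagents that add atoms: acetic anhydride, CC(=O)OC(C)=O
Why: DMAP-catalysed O-acylation installs the target's acetate at the start and deactivates the 2,3-alkene toward the later electrophilic steps; no stereocentre is formed.

**Step 2**
Reactants: 2 (2E,6E,10E)-geranylgeranyl acetate
Product: 3 (2E,6E,10E,14E)-16-hydroxygeranylgeranyl acetate
Conditions: SeO2 (0.2 equiv), t-BuOOH (3 equiv), salicylic acid (0.1 equiv), CH2Cl2, 0 °C → rt; stop at partial conversion and recycle 2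
Reagents that add atoms: tert-butyl hydroperoxide, CC(C)(C)OO (oxygen relayed through catalytic selenium dioxide, O=[Se]=O)
Why: Sharpless SeO2/t-BuOOH allylic oxidation (ene reaction, then [2,3]-sigmatropic shift) attacks the most electron-rich terminal isopropylidene at its E-methyl group, and this E geometry later places C-18 equatorial.

**Step 3**
Reactants: 3 (2E,6E,10E,14E)-16-hydroxygeranylgeranyl acetate
Product: 4 (14R,15R)-14,15-epoxy-16-hydroxygeranylgeranyl acetate
Conditions: Ti(OiPr)4 (10 mol%), D-(−)-diethyl tartrate (13 mol%), t-BuOOH (2 equiv, anhydrous), 4 Å MS, CH2Cl2, −20 °C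
Reagents that add atoms: tert-butyl hydroperoxide, CC(C)(C)OO
Why: Sharpless asymmetric epoxidation touches only the allylic-alcohol alkene, and D-(−)-tartrate gives the (14R,15R)-epoxide (the mirror image of the (2S,3S) products that L-(+)-tartrate gives with E-allylic alcohols), which is the only source of absolute configuration in the route.

**Step 4**
Reactants: 4 (14R,15R)-14,15-epoxy-16-hydroxygeranylgeranyl acetate
Product: 8 15-acetoxy-ent-halima-1(10),13E-diene-3,18-diol (3R,4S,5S,8R,9S), via ent-labd-13-en-8-yl cation 5 (not isolated), via ent-labd-13-en-9-yl cation 6 (not isolated), via ent-halim-13-en-10-yl cation 7 (not isolated)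
Conditions: BF3·OEt2 (3 equiv), CH2Cl2 (5 mM), −78 → −30 °C; Et3N quench at −78 °C, then aq. NaHCO3
Reagents that add atoms: none
Why: Proposed new method: BF3 opens the epoxide at the tertiary carbon (labdane C-4) with anti attack of the neighbouring alkene, and all-chair Stork–Eschenmoser folding (epoxide oxygen equatorial at C-3, the E-CH2O arm equatorial at C-4) closes ring A and then ring B to the 8-yl cation 5, which sets 3R, 4S and 5S; in the non-basic BF3/CH2Cl2 medium 5 should live long enough for the antiperiplanar 1,2-H shift (H-9β→C-8, sets 8R) and 1,2-methyl shift (Me-10α→C-9, sets 9S) through 6 to the 10-yl cation 7, which is expected to lose the unhindered H-1 rather than H-5 (flanked by the quaternary C-4 and its two BF3-bound oxygens) when quenched cold; the closest known reactions are BF3-promoted epoxy-polyene bicyclisations and BF3-induced 8-yl→10-yl friedo shifts of drimanes and labdanes, here merged in one flask, with the acetate-deactivated 13,14-alkene preventing a third ring closure.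

**Step 5**
Reactants: 8 15-acetoxy-ent-halima-1(10),13E-diene-3,18-diol
Product: 9 cyclic 3,18-thionocarbonate of 8 (1,3-dioxane-2-thione fused at C-3/C-4)
Conditions: 1,1'-thiocarbonyldiimidazole (1.5 equiv), DMAP (0.2 equiv), toluene, 80 °C
Reagents that add atoms: 1,1'-thiocarbonyldiimidazole, S=C(n1ccnc1)n1ccnc1
Why: The trans-diequatorial 1,3-diol closes readily to the six-membered cyclic thionocarbonate by double thioacylation; no stereocentre is touched.

**Step 6**
Reactants: 9 cyclic 3,18-thionocarbonate of 8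
Product: 11 15-acetoxy-ent-halima-1(10),13E-dien-18-ol (4S,5S,8R,9S), via S-silyl thiolcarbonate 10 (not isolated)
Conditions: (Me3Si)3SiH (2 equiv), AIBN (0.2 equiv), toluene, 90 °C; then MeOH/H2O, silica gel, rt
Reagents that add atoms: none
Why: Barton–McCombie-type radical deoxygenation of a cyclic thionocarbonate: the silyl radical adds to C=S and β-scission breaks the secondary C3–O bond in preference to the neopentyl primary C18–O bond, the C-3 radical is reduced by the silane, and 10 collapses to the alcohol with loss of COS on methanolic work-up, removing the C-3 stereocentre and leaving the others, the acetate and both alkenes untouched.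

**Step 7**
Reactants: 11 15-acetoxy-ent-halima-1(10),13E-dien-18-ol
Product: 13 15-acetoxy-ent-halima-1(10),13E-dien-18-oic acid (4S,5S,8R,9S), via C-18 aldehyde 12 (not isolated)
Conditions: TEMPO (0.3 equiv), PhI(OAc)2 (2.5 equiv), MeCN/pH 7 buffer (1:1), rt
Reagents that add atoms: water, O
Why: Nitroxyl/iodine(III) oxidation in water (Epp–Widlanski conditions) takes the alcohol to aldehyde 12, whose hydrate is oxidised again to the acid under neutral conditions that spare the acetate, both alkenes and the quaternary C-4 centre.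

**Compound list**
1 | (2E,6E,10E)-geranylgeraniol, (2E,6E,10E)-3,7,11,15-tetramethylhexadeca-2,6,10,14-tetraen-1-ol | CC(C)=CCC/C(C)=C/CC/C(C)=C/CC/C(C)=C/CO | starting material
2 | (2E,6E,10E)-geranylgeranyl acetate | CC(C)=CCC/C(C)=C/CC/C(C)=C/CC/C(C)=C/COC(C)=O | intermediate
3 | (2E,6E,10E,14E)-16-hydroxygeranylgeranyl acetate (CH2OH trans to the chain) | OC/C(C)=C/CC/C(C)=C/CC/C(C)=C/CC/C(C)=C/COC(C)=O | intermediate
4 | (14R,15R)-14,15-epoxy-16-hydroxygeranylgeranyl acetate, (2E,6E,10E)-13-[(2R,3R)-3-(hydroxymethyl)-3-methyloxiran-2-yl]-3,7,11-trimethyltrideca-2,6,10-trien-1-yl acetate | OC[C@@]1(C)O[C@@H]1CC/C(C)=C/CC/C(C)=C/CC/C(C)=C/COC(C)=O | intermediate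
5 | 15-acetoxy-3,18-dihydroxy-ent-labd-13E-en-8-yl cation (not isolated; H-5β, H-9β, Me-10α; oxygens BF3-bound in the flask, drawn as OH) | CC(=O)OC/C=C(\C)CC[C@@H]1[C+](C)CC[C@@H]2[C@@](C)(CO)[C@H](O)CC[C@@]12C | intermediate
6 | 15-acetoxy-3,18-dihydroxy-ent-labd-13E-en-9-yl cation (not isolated; H-8β, Me-10α) | CC(=O)OC/C=C(\C)CC[C+]1[C@H](C)CC[C@@H]2[C@@](C)(CO)[C@H](O)CC[C@@]12C | intermediate
7 | 15-acetoxy-3,18-dihydroxy-ent-halim-13E-en-10-yl cation (not isolated; H-8β, Me on C-9 α, side chain β) | CC(=O)OC/C=C(\C)CC[C@]1(C)[C+]2CC[C@@H](O)[C@](C)(CO)[C@H]2CC[C@H]1C | intermediate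
8 | 15-acetoxy-ent-halima-1(10),13E-diene-3,18-diol (3R,4S,5S,8R,9S; equatorial 3-OH, equatorial CH2OH) | CC(=O)OC/C=C(\C)CC[C@]1(C)C2=CC[C@@H](O)[C@](C)(CO)[C@H]2CC[C@H]1C | intermediate
9 | cyclic 3,18-thionocarbonate of 8 (1,3-dioxane-2-thione fused at C-3/C-4; 3R,4S,5S,8R,9S) | CC(=O)OC/C=C(\C)CC[C@]1(C)C2=CC[C@H]3OC(=S)OC[C@]3(C)[C@H]2CC[C@H]1C | intermediate
10 | O-(15-acetoxy-ent-halima-1(10),13E-dien-18-yl) S-[tris(trimethylsilyl)silyl] thiocarbonate (not isolated) | CC(=O)OC/C=C(\C)CC[C@]1(C)C2=CCC[C@](C)(COC(=O)S[Si]([Si](C)(C)C)([Si](C)(C)C)[Si](C)(C)C)[C@H]2CC[C@H]1C | intermediate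
11 | 15-acetoxy-ent-halima-1(10),13E-dien-18-ol (4S,5S,8R,9S) | CC(=O)OC/C=C(\C)CC[C@]1(C)C2=CCC[C@](C)(CO)[C@H]2CC[C@H]1C | intermediate
12 | 15-acetoxy-ent-halima-1(10),13E-dien-18-al (not isolated; 4S,5S,8R,9S) | CC(=O)OC/C=C(\C)CC[C@]1(C)C2=CCC[C@](C)(C=O)[C@H]2CC[C@H]1C | intermediate
13 | 15-acetoxy-ent-halima-1(10),13E-dien-18-oic acid (4S,5S,8R,9S), CNP0276297.1 | CC(=O)OC/C=C(\C)CC[C@]1(C)C2=CCC[C@](C)(C(=O)O)[C@H]2CC[C@H]1C | target

**Step count and risk**
Total steps: 7. Longest linear sequence: 7 (fully linear from 1).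

The three steps most likely to fail are 4, 6 and 7.

Step 4 (cascade). The cascade may stop at the labdane stage, or the C-10 cation may give the more substituted Δ5(10) alkene instead of Δ1(10). The fallback replaces the single E1-terminated cascade with a cyclise, trap and eliminate sequence that fixes the alkene position by stereoelectronics. Setting out from 4, MeAlCl2 (3 equiv, CH2Cl2, −78 °C, Et3N quench) gives the kinetic exocyclic alkene 15-acetoxy-ent-labda-8(17),13E-diene-3,18-diol F1. F1 is re-ionised at C-8 with HCl/SnCl4 (CH2Cl2, −78 → −40 °C), so that the H-9→C-8 and Me-10→C-9 shifts run in a chloride-rich medium and the C-10 cation is captured by chloride anti to the departing methyl, giving 15-acetoxy-10β-chloro-ent-halim-13E-ene-3,18-diol F2 (chlorine cis to H-5). DBU (toluene, 80 °C) then effects an anti E2 elimination that can only use H-1α, because H-5 is syn to chlorine, and the sequence comes back to the route at 8.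

Step 6 (regioselective deoxygenation). The cyclic thionocarbonate may fragment toward C-18, or the C-3 radical may be intercepted. The fallback enforces the regiochemistry by protection instead of by radical stability. Setting out from 8 (steps 5 and 6 are both replaced), TBSCl/imidazole (CH2Cl2, 0 °C) silylates only the primary alcohol to give 15-acetoxy-18-(tert-butyldimethylsilyloxy)-ent-halima-1(10),13E-dien-3-ol F3. Thiocarbonyldiimidazole/DMAP (toluene, 90 °C) gives its 3-O-(imidazol-1-ylthiocarbonyl) derivative F4. (Me3Si)3SiH/AIBN (toluene, 90 °C) gives 15-acetoxy-18-(tert-butyldimethylsilyloxy)-ent-halima-1(10),13E-diene F5. HF·pyridine (THF, 0 °C) removes the silyl group and the sequence comes back to the route at 11.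

Step 7 (one-pot oxidation). The neopentyl aldehyde next to the quaternary C-4 may hydrate poorly, so that the nitroxyl oxidation stalls. The fallback splits the oxidation into two mechanistically different operations. Setting out from 11, Dess–Martin periodinane (CH2Cl2, NaHCO3, rt) gives the aldehyde 12, now isolated. Pinnick–Lindgren oxidation (NaClO2, NaH2PO4, 2-methyl-2-butene, t-BuOH/H2O, 0 °C → rt; the scavenger protects both alkenes from HOCl) then comes back to the route at 13. This path makes no compound outside the list (none F0).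

**Further compounds**
F1 | step 4 | 15-acetoxy-ent-labda-8(17),13E-diene-3,18-diol (3R,4S,5S,9R,10S) | CC(=O)OC/C=C(\C)CC[C@@H]1C(=C)CC[C@@H]2[C@@](C)(CO)[C@H](O)CC[C@@]12C
F2 | step 4 | 15-acetoxy-10β-chloro-ent-halim-13E-ene-3,18-diol (3R,4S,5R,8R,9S,10R; Cl cis to H-5) | CC(=O)OC/C=C(\C)CC[C@]1(C)[C@@]2(Cl)CC[C@@H](O)[C@](C)(CO)[C@H]2CC[C@H]1C
F3 | step 6 | 15-acetoxy-18-(tert-butyldimethylsilyloxy)-ent-halima-1(10),13E-dien-3-ol (3R) | CC(=O)OC/C=C(\C)CC[C@]1(C)C2=CC[C@@H](O)[C@](C)(CO[Si](C)(C)C(C)(C)C)[C@H]2CC[C@H]1C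
F4 | step 6 | 3-O-(imidazol-1-ylthiocarbonyl) derivative of F3 | CC(=O)OC/C=C(\C)CC[C@]1(C)C2=CC[C@@H](OC(=S)n3ccnc3)[C@](C)(CO[Si](C)(C)C(C)(C)C)[C@H]2CC[C@H]1C
F5 | step 6 | 15-acetoxy-18-(tert-butyldimethylsilyloxy)-ent-halima-1(10),13E-diene | CC(=O)OC/C=C(\C)CC[C@]1(C)C2=CCC[C@](C)(CO[Si](C)(C)C(C)(C)C)[C@H]2CC[C@H]1C
F0 | step 7 | none | none
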